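**Retrosynthetic overview**
1. Target ⇒ Yamaguchi esterification of the C6 alcohol 36 with (2S,3R)-2,3-dimethyloxirane-2-carboxylic acid 40 (tiglic acid; Sharpless epoxidation; RuO4 oxidation).
2. Furanone (formed last) ⇒ gold-catalysed transannular 5-endo cyclisation of the macrocyclic α'-hydroxy ynone 34; ten-membered carbocycle (formed second) ⇒ Nozaki–Hiyama–Kishi closure of C1–C2 (iodoalkyne onto the C1 aldehyde).
3. Z-enyne ⇒ Sonogashira coupling on Z-vinyl iodide 27, made from propynyl ketone 19 by Noyori reduction (sets C6), trans-hydrosilylation and iododesilylation; exocyclic methylene ⇒ Eschenmoser (Mannich) methylenation.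
4. trans-γ-Lactone (formed first; sets C7 and C8) ⇒ intermolecular Evans boron syn-aldol of succinate imide 11 with aldehyde 7, then lactonisation. This is the key fragment union (C7–C8).
5. Aldehyde 7 (C10) ⇒ Sharpless epoxidation of methallyl alcohol, vinyl Grignard opening, acetonide, ozonolysis. Ring order: lactone → carbocycle → furanone.

Assumption: the SMILES is read as the 4Z,6R,7R,8S,10R germacranolide (C1 ketone, C2=C3 in the furanone, O bridge C3–O–C10, lactone closed on O-8, ester on O-6) with a (2S,3R)-epoxy ester; labels C1–C15 below use this numbering.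

**Step 1**
Reactants: 1 2-methylprop-2-en-1-ol
Product: 2 [(2S)-2-methyloxiran-2-yl]methanol
Conditions: Ti(OiPr)4 (5 mol%), L-(+)-DIPT (6 mol%), cumene hydroperoxide, 4 Å MS, CH2Cl2, −20 °C
Reagents that add atoms: cumene hydroperoxide CC(C)(OO)c1ccccc1
Why: Sharpless asymmetric epoxidation; the L-(+)-tartrate titanium catalyst delivers oxygen to one alkene face and sets the future C10 (about 90–95% ee, the minor antipode being removed as a diastereomer after step 6).

**Step 2**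
Reactants: 2 [(2S)-2-methyloxiran-2-yl]methanol; 3 vinylmagnesium bromide
Product: 4 (2R)-2-methylpent-4-ene-1,2-diol
Conditions: 3 (3 equiv), CuI (10 mol%), THF, −30 → 0 °C; aq NH4Cl
Reagents that add atoms: none
Why: Copper-catalysed Grignard epoxide opening (SN2) at the unsubstituted CH2, so the quaternary centre is untouched and only its CIP label changes.

**Step 3**
Reactants: 4 (2R)-2-methylpent-4-ene-1,2-diol
Product: 5 (4R)-2,2,4-trimethyl-4-(prop-2-en-1-yl)-1,3-dioxolane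
Conditions: 2,2-dimethoxypropane, PPTS (cat.), CH2Cl2, rt
Reagents that add atoms: 2,2-dimethoxypropane COC(C)(C)OC
Why: Acid-catalysed transacetalisation masks the C1/C10 diol as an acetonide that survives every step up to step 16.

**Step 4**
Reactants: 5 (4R)-2,2,4-trimethyl-4-(prop-2-en-1-yl)-1,3-dioxolane
Product: 7 2-[(4R)-2,2,4-trimethyl-1,3-dioxolan-4-yl]acetaldehyde, via ozonide 6 (not isolated)
Conditions: O3, CH2Cl2, −78 °C; then PPh3, −78 °C → rt
Reagents that add atoms: ozone [O-][O+]=O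
Why: Ozonolysis with reductive work-up cleaves the terminal alkene to the C8 aldehyde without touching the acetal or the quaternary centre.

**Step 5**
Reactants: 8 (4R)-4-benzyl-1,3-oxazolidin-2-one; 9 methyl 4-chloro-4-oxobutanoate
Product: 11 methyl 4-[(4R)-4-benzyl-2-oxo-1,3-oxazolidin-3-yl]-4-oxobutanoate, via N-lithio oxazolidinone 10 (not isolated)
Conditions: n-BuLi, THF, −78 °C; then 9, −78 → 0 °C
Reagents that add atoms: none
Why: N-acylation of the lithiated Evans auxiliary by the acid chloride gives the succinate imide that carries C6, C7, C11 and C12.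

**Step 6**
Reactants: 11 methyl 4-[(4R)-4-benzyl-2-oxo-1,3-oxazolidin-3-yl]-4-oxobutanoate; 7 2-[(4R)-2,2,4-trimethyl-1,3-dioxolan-4-yl]acetaldehyde
Product: 14 (4R)-4-benzyl-3-{[(2S,3R)-5-oxo-2-{[(4R)-2,2,4-trimethyl-1,3-dioxolan-4-yl]methyl}oxolan-3-yl]carbonyl}-1,3-oxazolidin-2-one, via dibutylboron Z-enolate 12 (not isolated), via syn-aldol adduct 13 (not isolated)
Conditions: Bu2BOTf, iPr2NEt, CH2Cl2, 0 °C; 7, −78 → 0 °C; pH 7 buffer, MeOH, H2O2; then PPTS (cat.), CH2Cl2, rt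
Reagents that add atoms: none
Why: Evans boron syn-aldol joins the two fragments at C7–C8 through a Zimmerman–Traxler chair in which the aldehyde adds to the Z-enolate face opposite the benzyl group (C7 R, C8 S), and the γ-hydroxy ester then closes to the trans-lactone.

**Step 7**
Reactants: 14 lactone imide
Product: 16 (2S,3R)-5-oxo-2-{[(4R)-2,2,4-trimethyl-1,3-dioxolan-4-yl]methyl}oxolane-3-carboxylic acid, via peroxy acid 15 (not isolated)
Conditions: LiOH, H2O2, THF/H2O, 0 °C; Na2SO3; HCl to pH 3 at 0 °C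
Reagents that add atoms: hydrogen peroxide OO
Why: Hydroperoxide cleavage of the Evans auxiliary attacks the exocyclic imide carbonyl selectively, sulfite reduces the peracid, and any lactone opened by hydroxide recloses on acidification with no stereocentre touched.

**Step 8**
Reactants: 16 lactone acid; 17 propyne
Product: 19 (4R,5S)-4-(but-2-ynoyl)-5-{[(4R)-2,2,4-trimethyl-1,3-dioxolan-4-yl]methyl}oxolan-2-one, via acid chloride 18 (not isolated)
Conditions: 1-chloro-N,N,2-trimethylprop-1-en-1-amine, CH2Cl2, 0 °C → rt; then propyne (excess), PdCl2(PPh3)2 (2 mol%), CuI (4 mol%), Et3N, THF, 0 °C → rt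
Reagents that add atoms: none
Why: Neutral acid chloride formation (safe for the acetonide) followed by acyl Sonogashira coupling gives the C6 ynone; any C7 epimerisation returns the favoured trans-lactone.

**Step 9**
Reactants: 19 ynone
Product: 20 (4S,5S)-4-[(1S)-1-hydroxybut-2-yn-1-yl]-5-{[(4R)-2,2,4-trimethyl-1,3-dioxolan-4-yl]methyl}oxolan-2-one
Conditions: Ru(p-cymene)[(S,S)-TsDPEN] (2 mol%), iPrOH, rt
Reagents that add atoms: none
Why: Noyori asymmetric transfer hydrogenation reduces the ynone under catalyst control (alkynyl versus alkyl differentiation) to the (S)-propargylic carbinol, which is the spatial arrangement of C6 in the target.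

**Step 10**
Reactants: 20 propargylic alcohol
Product: 21 (4S,5S)-4-[(1S,2Z)-1-hydroxy-3-(triethylsilyl)but-2-en-1-yl]-5-{[(4R)-2,2,4-trimethyl-1,3-dioxolan-4-yl]methyl}oxolan-2-one
Conditions: [Cp*Ru(MeCN)3]PF6 (3 mol%), Et3SiH, CH2Cl2, 0 °C → rt
Reagents that add atoms: triethylsilane CC[SiH](CC)CC
Why: Trost ruthenium-catalysed trans-hydrosilylation adds H and Si anti across the alkyne, with the propargylic hydroxyl directing silicon to the distal carbon C4, so silicon ends cis to C6 (Z) under neutral conditions that spare the lactone.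

**Step 11**
Reactants: 21 vinylsilane
Product: 22 (4S,5S)-4-[(1S,2Z)-1-hydroxy-3-iodobut-2-en-1-yl]-5-{[(4R)-2,2,4-trimethyl-1,3-dioxolan-4-yl]methyl}oxolan-2-one
Conditions: NIS, 2,6-lutidine, HFIP, 0 °C, dark
Reagents that add atoms: N-iodosuccinimide O=C1CCC(=O)N1I
Why: Iododesilylation is an ipso substitution that proceeds with retention, converting the Z-vinylsilane into the Z-vinyl iodide (iodine on C4, cis to C6).

**Step 12**
Reactants: 22 vinyl iodide alcohol
Product: 23 (4R,5S)-4-[(1S,2Z)-1-{[tert-butyl(dimethyl)silyl]oxy}-3-iodobut-2-en-1-yl]-5-{[(4R)-2,2,4-trimethyl-1,3-dioxolan-4-yl]methyl}oxolan-2-one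
Conditions: TBSOTf, 2,6-lutidine, CH2Cl2, −78 → 0 °C
Reagents that add atoms: tert-butyldimethylsilyl triflate CC(C)(C)[Si](C)(C)OS(=O)(=O)C(F)(F)F
Why: Silylation protects the C6 hydroxyl against the enolate chemistry and the oxidations that follow.

**Step 13**
Reactants: 23 silyl ether lactone
Product: 27 (4R,5S)-4-[(1S,2Z)-1-{[tert-butyl(dimethyl)silyl]oxy}-3-iodobut-2-en-1-yl]-3-methylidene-5-{[(4R)-2,2,4-trimethyl-1,3-dioxolan-4-yl]methyl}oxolan-2-one, via lithium enolate 24 (not isolated), via Mannich base 25 (not isolated), via trimethylammonium iodide 26 (not isolated)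
Conditions: LiHMDS, THF, −78 °C; Eschenmoser's salt, −78 °C → rt; MeI, THF/MeOH, rt; aq NaHCO3, CH2Cl2, rt
Reagents that add atoms: Eschenmoser's salt C=[N+](C)C.[I-]
Why: Eschenmoser methylenation (Mannich reaction of the lactone enolate, N-methylation, elimination) installs the exocyclic methylene while C6 is still sp3 and every other group is base-stable, and the transient C11 centre becomes planar.

**Step 14**
Reactants: 27 methylene lactone vinyl iodide; 28 ethynyltrimethylsilane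
Product: 29 (4R,5S)-4-[(1R,2Z)-1-{[tert-butyl(dimethyl)silyl]oxy}-3-methyl-5-(trimethylsilyl)pent-2-en-4-yn-1-yl]-3-methylidene-5-{[(4R)-2,2,4-trimethyl-1,3-dioxolan-4-yl]methyl}oxolan-2-one
Conditions: PdCl2(PPh3)2 (5 mol%), CuI (10 mol%), Et3N, THF, rt
Reagents that add atoms: none
Why: Sonogashira coupling replaces the iodide with retention of the Z geometry, copper acetylide transmetalation at room temperature being much faster than any Heck reaction with the enoate.

**Step 15**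
Reactants: 29 silyl enyne
Product: 30 (4R,5S)-4-[(1R,2Z)-1-{[tert-butyl(dimethyl)silyl]oxy}-5-iodo-3-methylpent-2-en-4-yn-1-yl]-3-methylidene-5-{[(4R)-2,2,4-trimethyl-1,3-dioxolan-4-yl]methyl}oxolan-2-one
Conditions: NIS, AgNO3 (20 mol%), acetone, rt, dark
Reagents that add atoms: N-iodosuccinimide O=C1CCC(=O)N1I
Why: Silver-catalysed iododesilylation converts the alkynylsilane directly into the iodoalkyne under neutral conditions that the methylene lactone tolerates.

**Step 16**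
Reactants: 30 iodoalkyne acetonide
Product: 31 (4R,5S)-4-[(1R,2Z)-1-{[tert-butyl(dimethyl)silyl]oxy}-5-iodo-3-methylpent-2-en-4-yn-1-yl]-5-[(2R)-2,3-dihydroxy-2-methylpropyl]-3-methylideneoxolan-2-one
Conditions: AcOH/H2O (4:1), rt
Reagents that add atoms: none
Why: Mild acetal hydrolysis frees the C1/C10 diol while the hindered secondary silyl ether, the iodoalkyne and the enoate survive.

**Step 17**
Reactants: 31 diol
Product: 32 (4R,5S)-4-[(1R,2Z)-1-{[tert-butyl(dimethyl)silyl]oxy}-5-iodo-3-methylpent-2-en-4-yn-1-yl]-5-[(2R)-2-hydroxy-2-methyl-3-oxopropyl]-3-methylideneoxolan-2-one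
Conditions: TEMPO (20 mol%), PhI(OAc)2, CH2Cl2, rt
Reagents that add atoms: none
Why: Oxoammonium (TEMPO) oxidation takes only the primary alcohol to the C1 aldehyde and cannot cleave the diol or touch the tertiary alcohol.

**Step 18**
Reactants: 32 hydroxy aldehyde
Product: 33 (4Z,6R,7R,8S,10R)-6-{[tert-butyl(dimethyl)silyl]oxy}-1,10-dihydroxygermacra-4,11(13)-dien-2-yn-12,8-olide (C1 epimers)
Conditions: CrCl2 (8 equiv), NiCl2 (5 mol%), THF (0.003 M), rt, slow addition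
Reagents that add atoms: none
Why: Intramolecular Nozaki–Hiyama–Kishi alkynylation forms C1–C2 chemoselectively at high dilution and closes the ten-membered enyne ring; the new C1 carbinol centre is irrelevant because it is oxidised next.

**Step 19**
Reactants: 33 macrocyclic diol
Product: 34 (4Z,6R,7R,8S,10R)-6-{[tert-butyl(dimethyl)silyl]oxy}-10-hydroxy-1-oxogermacra-4,11(13)-dien-2-yn-12,8-olide
Conditions: Dess–Martin periodinane, CH2Cl2, 0 °C → rt
Reagents that add atoms: none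
Why: Dess–Martin oxidation converts both C1 epimers of the propargylic alcohol into one ynone and leaves the tertiary C10 hydroxyl free.

**Step 20**
Reactants: 34 hydroxy ynone
Product: 35 (4Z,6R,7R,8S,10R)-6-{[tert-butyl(dimethyl)silyl]oxy}-3,10-epoxy-1-oxogermacra-2,4,11(13)-trien-12,8-olide
Conditions: (4-CF3C6H4)3PAuCl (5 mol%), AgOTf (5 mol%), toluene, rt
Reagents that add atoms: none
Why: Gold-catalysed 5-endo-dig cycloisomerisation (intramolecular oxa-Michael addition of the C10 hydroxyl to C3 of the activated ynone) builds the 3(2H)-furanone transannularly with C10 unchanged.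

**Step 21**
Reactants: 35 silyl-protected furanone
Product: 36 (4Z,6R,7S,8S,10R)-6-hydroxy-3,10-epoxy-1-oxogermacra-2,4,11(13)-trien-12,8-olide
Conditions: HF·pyridine, pyridine, THF, 0 °C → rt
Reagents that add atoms: none
Why: Buffered fluoride desilylation frees the C6 alcohol without adding a nucleophile to the methylene lactone (the 7S label is a CIP priority change only).

**Step 22**
Reactants: 37 (2E)-2-methylbut-2-enoic acid (tiglic acid)
Product: 38 (2E)-2-methylbut-2-en-1-ol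
Conditions: LiAlH4, Et2O, 0 °C → rt
Reagents that add atoms: none
Why: Hydride reduction of the conjugated acid occurs 1,2 and keeps the E geometry that defines the cis-dimethyl epoxide.

**Step 23**
Reactants: 38 (2E)-2-methylbut-2-en-1-ol
Product: 39 [(2R,3R)-2,3-dimethyloxiran-2-yl]methanol
Conditions: Ti(OiPr)4 (10 mol%), D-(−)-DIPT (12 mol%), t-BuOOH, 4 Å MS, CH2Cl2, −20 °C
Reagents that add atoms: tert-butyl hydroperoxide CC(C)(C)OO
Why: Sharpless asymmetric epoxidation with the D-(−)-tartrate catalyst sets both epoxide centres by syn oxygen delivery to the face opposite to that used in step 1.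

**Step 24**
Reactants: 39 epoxy alcohol
Product: 40 (2S,3R)-2,3-dimethyloxirane-2-carboxylic acid
Conditions: RuCl3 hydrate (2 mol%), NaIO4, MeCN/EtOAc/H2O, rt
Reagents that add atoms: sodium periodate [Na+].[O-]I(=O)(=O)=O; water O
Why: Catalytic RuO4 oxidation takes the primary alcohol to the acid without opening the epoxide (the C2 label changes from R to S by CIP priority only).

**Step 25**
Reactants: 36 C6 alcohol; 40 (2S,3R)-2,3-dimethyloxirane-2-carboxylic acid
Product: 42 (4Z,6R,7R,8S,10R)-6-{[(2S,3R)-2,3-dimethyloxirane-2-carbonyl]oxy}-3,10-epoxy-1-oxogermacra-2,4,11(13)-trien-12,8-olide, via mixed anhydride 41 (not isolated)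
Conditions: 40, 2,4,6-trichlorobenzoyl chloride, Et3N, THF, rt; then 36, DMAP, toluene, rt
Reagents that add atoms: none
Why: Yamaguchi esterification acylates the hindered C6 alcohol through the acylpyridinium of the α-quaternary acid under mild conditions, with C6 and both epoxide centres untouched.

**Compound list**
1 | 2-methylprop-2-en-1-ol | C=C(C)CO | starting material
2 | [(2S)-2-methyloxiran-2-yl]methanol | C[C@]1(CO)CO1 | intermediate
3 | vinylmagnesium bromide | C=C[Mg]Br | starting material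
4 | (2R)-2-methylpent-4-ene-1,2-diol | C[C@](O)(CO)CC=C | intermediate
5 | (4R)-2,2,4-trimethyl-4-(prop-2-en-1-yl)-1,3-dioxolane | C[C@@]1(CC=C)COC(C)(C)O1 | intermediate
6 | (4R)-2,2,4-trimethyl-4-(1,2,4-trioxolan-3-ylmethyl)-1,3-dioxolane (ozonide) | C[C@@]1(CC2OCOO2)COC(C)(C)O1 | intermediate
7 | 2-[(4R)-2,2,4-trimethyl-1,3-dioxolan-4-yl]acetaldehyde | C[C@@]1(CC=O)COC(C)(C)O1 | intermediate
8 | (4R)-4-benzyl-1,3-oxazolidin-2-one | O=C1N[C@H](Cc2ccccc2)CO1 | starting material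
9 | methyl 4-chloro-4-oxobutanoate | COC(=O)CCC(Cl)=O | starting material
10 | N-lithio-(4R)-4-benzyl-1,3-oxazolidin-2-one | [Li]N1[C@H](Cc2ccccc2)COC1=O | intermediate
11 | methyl 4-[(4R)-4-benzyl-2-oxo-1,3-oxazolidin-3-yl]-4-oxobutanoate | COC(=O)CCC(=O)N1[C@H](Cc2ccccc2)COC1=O | intermediate
12 | dibutylboron (Z)-enolate of 11 | COC(=O)C/C=C(\OB(CCCC)CCCC)N1[C@H](Cc2ccccc2)COC1=O | intermediate
13 | methyl (3R,4S)-3-{[(4R)-4-benzyl-2-oxo-1,3-oxazolidin-3-yl]carbonyl}-4-hydroxy-5-[(4R)-2,2,4-trimethyl-1,3-dioxolan-4-yl]pentanoate | COC(=O)C[C@@H](C(=O)N1[C@H](Cc2ccccc2)COC1=O)[C@@H](O)C[C@]3(C)COC(C)(C)O3 | intermediate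
14 | (4R)-4-benzyl-3-{[(2S,3R)-5-oxo-2-{[(4R)-2,2,4-trimethyl-1,3-dioxolan-4-yl]methyl}oxolan-3-yl]carbonyl}-1,3-oxazolidin-2-one | O=C1C[C@@H](C(=O)N2[C@H](Cc3ccccc3)COC2=O)[C@H](C[C@]4(C)COC(C)(C)O4)O1 | intermediate
15 | (2S,3R)-5-oxo-2-{[(4R)-2,2,4-trimethyl-1,3-dioxolan-4-yl]methyl}oxolane-3-carboperoxoic acid | O=C1C[C@@H](C(=O)OO)[C@H](C[C@]2(C)COC(C)(C)O2)O1 | intermediate
16 | (2S,3R)-5-oxo-2-{[(4R)-2,2,4-trimethyl-1,3-dioxolan-4-yl]methyl}oxolane-3-carboxylic acid | O=C1C[C@@H](C(=O)O)[C@H](C[C@]2(C)COC(C)(C)O2)O1 | intermediate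
17 | propyne | CC#C | starting material
18 | (2S,3R)-5-oxo-2-{[(4R)-2,2,4-trimethyl-1,3-dioxolan-4-yl]methyl}oxolane-3-carbonyl chloride | O=C1C[C@@H](C(Cl)=O)[C@H](C[C@]2(C)COC(C)(C)O2)O1 | intermediate
19 | (4R,5S)-4-(but-2-ynoyl)-5-{[(4R)-2,2,4-trimethyl-1,3-dioxolan-4-yl]methyl}oxolan-2-one | O=C1C[C@@H](C(=O)C#CC)[C@H](C[C@]2(C)COC(C)(C)O2)O1 | intermediate
20 | (4S,5S)-4-[(1S)-1-hydroxybut-2-yn-1-yl]-5-{[(4R)-2,2,4-trimethyl-1,3-dioxolan-4-yl]methyl}oxolan-2-one | O=C1C[C@@H]([C@H](O)C#CC)[C@H](C[C@]2(C)COC(C)(C)O2)O1 | intermediate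
21 | (4S,5S)-4-[(1S,2Z)-1-hydroxy-3-(triethylsilyl)but-2-en-1-yl]-5-{[(4R)-2,2,4-trimethyl-1,3-dioxolan-4-yl]methyl}oxolan-2-one | O=C1C[C@@H]([C@H](O)/C=C(C)\[Si](CC)(CC)CC)[C@H](C[C@]2(C)COC(C)(C)O2)O1 | intermediate
22 | (4S,5S)-4-[(1S,2Z)-1-hydroxy-3-iodobut-2-en-1-yl]-5-{[(4R)-2,2,4-trimethyl-1,3-dioxolan-4-yl]methyl}oxolan-2-one | O=C1C[C@@H]([C@H](O)/C=C(C)\I)[C@H](C[C@]2(C)COC(C)(C)O2)O1 | intermediate
23 | (4R,5S)-4-[(1S,2Z)-1-{[tert-butyl(dimethyl)silyl]oxy}-3-iodobut-2-en-1-yl]-5-{[(4R)-2,2,4-trimethyl-1,3-dioxolan-4-yl]methyl}oxolan-2-one | O=C1C[C@@H]([C@H](O[Si](C)(C)C(C)(C)C)/C=C(C)\I)[C@H](C[C@]2(C)COC(C)(C)O2)O1 | intermediate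
24 | lithium enolate of 23 | [Li]OC1=C[C@@H]([C@H](O[Si](C)(C)C(C)(C)C)/C=C(C)\I)[C@H](C[C@]2(C)COC(C)(C)O2)O1 | intermediate
25 | 3-[(dimethylamino)methyl] derivative of 23 (Mannich base, C3 epimers) | O=C1C(CN(C)C)[C@@H]([C@H](O[Si](C)(C)C(C)(C)C)/C=C(C)\I)[C@H](C[C@]2(C)COC(C)(C)O2)O1 | intermediate
26 | trimethylammonium iodide from 25 | O=C1C(C[N+](C)(C)C)[C@@H]([C@H](O[Si](C)(C)C(C)(C)C)/C=C(C)\I)[C@H](C[C@]2(C)COC(C)(C)O2)O1.[I-] | intermediate
27 | (4R,5S)-4-[(1S,2Z)-1-{[tert-butyl(dimethyl)silyl]oxy}-3-iodobut-2-en-1-yl]-3-methylidene-5-{[(4R)-2,2,4-trimethyl-1,3-dioxolan-4-yl]methyl}oxolan-2-one | O=C1C(=C)[C@@H]([C@H](O[Si](C)(C)C(C)(C)C)/C=C(C)\I)[C@H](C[C@]2(C)COC(C)(C)O2)O1 | intermediate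
28 | ethynyltrimethylsilane | C#C[Si](C)(C)C | starting material
29 | (4R,5S)-4-[(1R,2Z)-1-{[tert-butyl(dimethyl)silyl]oxy}-3-methyl-5-(trimethylsilyl)pent-2-en-4-yn-1-yl]-3-methylidene-5-{[(4R)-2,2,4-trimethyl-1,3-dioxolan-4-yl]methyl}oxolan-2-one | O=C1C(=C)[C@@H]([C@H](O[Si](C)(C)C(C)(C)C)/C=C(C)\C#C[Si](C)(C)C)[C@H](C[C@]2(C)COC(C)(C)O2)O1 | intermediate
30 | (4R,5S)-4-[(1R,2Z)-1-{[tert-butyl(dimethyl)silyl]oxy}-5-iodo-3-methylpent-2-en-4-yn-1-yl]-3-methylidene-5-{[(4R)-2,2,4-trimethyl-1,3-dioxolan-4-yl]methyl}oxolan-2-one | O=C1C(=C)[C@@H]([C@H](O[Si](C)(C)C(C)(C)C)/C=C(C)\C#CI)[C@H](C[C@]2(C)COC(C)(C)O2)O1 | intermediate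
31 | (4R,5S)-4-[(1R,2Z)-1-{[tert-butyl(dimethyl)silyl]oxy}-5-iodo-3-methylpent-2-en-4-yn-1-yl]-5-[(2R)-2,3-dihydroxy-2-methylpropyl]-3-methylideneoxolan-2-one | O=C1C(=C)[C@@H]([C@H](O[Si](C)(C)C(C)(C)C)/C=C(C)\C#CI)[C@H](C[C@@](C)(O)CO)O1 | intermediate
32 | (4R,5S)-4-[(1R,2Z)-1-{[tert-butyl(dimethyl)silyl]oxy}-5-iodo-3-methylpent-2-en-4-yn-1-yl]-5-[(2R)-2-hydroxy-2-methyl-3-oxopropyl]-3-methylideneoxolan-2-one | O=C1C(=C)[C@@H]([C@H](O[Si](C)(C)C(C)(C)C)/C=C(C)\C#CI)[C@H](C[C@@](C)(O)C=O)O1 | intermediate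
33 | (4Z,6R,7R,8S,10R)-6-{[tert-butyl(dimethyl)silyl]oxy}-1,10-dihydroxygermacra-4,11(13)-dien-2-yn-12,8-olide (C1 epimers) | C=C1C(=O)O[C@H]2C[C@@](C)(O)C(O)C#C/C(C)=C\[C@@H](O[Si](C)(C)C(C)(C)C)[C@H]12 | intermediate
34 | (4Z,6R,7R,8S,10R)-6-{[tert-butyl(dimethyl)silyl]oxy}-10-hydroxy-1-oxogermacra-4,11(13)-dien-2-yn-12,8-olide | C=C1C(=O)O[C@H]2C[C@@](C)(O)C(=O)C#C/C(C)=C\[C@@H](O[Si](C)(C)C(C)(C)C)[C@H]12 | intermediate
35 | (4Z,6R,7R,8S,10R)-6-{[tert-butyl(dimethyl)silyl]oxy}-3,10-epoxy-1-oxogermacra-2,4,11(13)-trien-12,8-olide | C=C1C(=O)O[C@H]2C[C@@]3(C)OC(=CC3=O)/C(C)=C\[C@@H](O[Si](C)(C)C(C)(C)C)[C@H]12 | intermediate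
36 | (4Z,6R,7S,8S,10R)-6-hydroxy-3,10-epoxy-1-oxogermacra-2,4,11(13)-trien-12,8-olide | C=C1C(=O)O[C@H]2C[C@@]3(C)OC(=CC3=O)/C(C)=C\[C@@H](O)[C@H]12 | intermediate
37 | (2E)-2-methylbut-2-enoic acid (tiglic acid) | C/C=C(\C)C(=O)O | starting material
38 | (2E)-2-methylbut-2-en-1-ol | C/C=C(\C)CO | intermediate
39 | [(2R,3R)-2,3-dimethyloxiran-2-yl]methanol | OC[C@@]1(C)O[C@@H]1C | intermediate
40 | (2S,3R)-2,3-dimethyloxirane-2-carboxylic acid | OC(=O)[C@@]1(C)O[C@@H]1C | intermediate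
41 | (2S,3R)-2,3-dimethyloxirane-2-carboxylic 2,4,6-trichlorobenzoic anhydride | O=C(OC(=O)[C@@]1(C)O[C@@H]1C)c1c(Cl)cc(Cl)cc1Cl | intermediate
42 | (4Z,6R,7R,8S,10R)-6-{[(2S,3R)-2,3-dimethyloxirane-2-carbonyl]oxy}-3,10-epoxy-1-oxogermacra-2,4,11(13)-trien-12,8-olide (CNP0258430.2) | C=C1C(=O)O[C@H]2C[C@@]3(C)OC(=CC3=O)/C(C)=C\[C@@H](OC(=O)[C@@]3(C)O[C@@H]3C)[C@H]12 | target

**Totals**
Total step count: 25. Longest linear sequence: 21 steps (steps 1–4, 6–21, 25).

**Three steps most likely to fail**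

Step 10 (regiochemistry of the trans-hydrosilylation next to the hindered lactone carbinol). The fallback sets out from ynone 19 and fixes the iodine position by conjugate addition instead of by hydroxyl direction. NaI/AcOH in MeCN at rt adds HI anti across the ynone to give the Z-β-iodo enone (4R,5S)-4-[(2Z)-3-iodobut-2-enoyl]-5-{[(4R)-2,2,4-trimethyl-1,3-dioxolan-4-yl]methyl}oxolan-2-one F1. Reduction of the ketone with (R)-2-methyl-CBS-oxazaborolidine and catecholborane (toluene, −78 °C, iodoalkenyl arm as the large group) must override the Felkin preference of the substrate, which favours the wrong C6 epimer. It comes back to the route at vinyl iodide 22, bypassing steps 9–11.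

Step 18 (closure of the strained ten-membered enyne ring at C1–C2). The fallback closes the ring at C3–C4 instead and sets out from vinyl iodide 27. AcOH/H2O removes the acetonide to give (4R,5S)-4-[(1S,2Z)-1-{[tert-butyl(dimethyl)silyl]oxy}-3-iodobut-2-en-1-yl]-5-[(2R)-2,3-dihydroxy-2-methylpropyl]-3-methylideneoxolan-2-one F2. TEMPO/PhI(OAc)2 then gives (4R,5S)-4-[(1S,2Z)-1-{[tert-butyl(dimethyl)silyl]oxy}-3-iodobut-2-en-1-yl]-5-[(2R)-2-hydroxy-2-methyl-3-oxopropyl]-3-methylideneoxolan-2-one F3. Ethynylmagnesium bromide (THF, −78 °C, aldehyde faster than enoate) gives (4R,5S)-4-[(1S,2Z)-1-{[tert-butyl(dimethyl)silyl]oxy}-3-iodobut-2-en-1-yl]-5-[(2R)-2,3-dihydroxy-2-methylpent-4-yn-1-yl]-3-methylideneoxolan-2-one F4 as C1 epimers. Intramolecular Sonogashira coupling (Pd(PPh3)4, CuI, Et3N, THF, high dilution) joins the terminal alkyne to the Z-vinyl iodide and comes back to the route at macrocyclic diol 33, bypassing steps 14–18.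

Step 20 (transannular furanone closure on the hydroxy ynone). The fallback reverses the order of oxidation and cyclisation and sets out from macrocyclic diol 33. AgOTf (10 mol%, CH2Cl2, rt; (Ph3P)AuNTf2 as alternative) effects 5-endo-dig hydroalkoxylation of the unactivated alkyne by the tertiary C10 hydroxyl to give (4Z,6R,7R,8S,10R)-6-{[tert-butyl(dimethyl)silyl]oxy}-3,10-epoxy-1-hydroxygermacra-2,4,11(13)-trien-12,8-olide F5, which cannot aromatise because C10 is quaternary. MnO2 in CH2Cl2 oxidises the allylic C1 carbinol and comes back to the route at furanone 35, bypassing steps 19–20.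

**Further compounds**
F1 | step 10 | (4R,5S)-4-[(2Z)-3-iodobut-2-enoyl]-5-{[(4R)-2,2,4-trimethyl-1,3-dioxolan-4-yl]methyl}oxolan-2-one | O=C1C[C@@H](C(=O)/C=C(C)\I)[C@H](C[C@]2(C)COC(C)(C)O2)O1
F2 | step 18 | (4R,5S)-4-[(1S,2Z)-1-{[tert-butyl(dimethyl)silyl]oxy}-3-iodobut-2-en-1-yl]-5-[(2R)-2,3-dihydroxy-2-methylpropyl]-3-methylideneoxolan-2-one | O=C1C(=C)[C@@H]([C@H](O[Si](C)(C)C(C)(C)C)/C=C(C)\I)[C@H](C[C@@](C)(O)CO)O1
F3 | step 18 | (4R,5S)-4-[(1S,2Z)-1-{[tert-butyl(dimethyl)silyl]oxy}-3-iodobut-2-en-1-yl]-5-[(2R)-2-hydroxy-2-methyl-3-oxopropyl]-3-methylideneoxolan-2-one | O=C1C(=C)[C@@H]([C@H](O[Si](C)(C)C(C)(C)C)/C=C(C)\I)[C@H](C[C@@](C)(O)C=O)O1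
F4 | step 18 | (4R,5S)-4-[(1S,2Z)-1-{[tert-butyl(dimethyl)silyl]oxy}-3-iodobut-2-en-1-yl]-5-[(2R)-2,3-dihydroxy-2-methylpent-4-yn-1-yl]-3-methylideneoxolan-2-one (C1 epimers) | O=C1C(=C)[C@@H]([C@H](O[Si](C)(C)C(C)(C)C)/C=C(C)\I)[C@H](C[C@@](C)(O)C(O)C#C)O1
F5 | step 20 | (4Z,6R,7R,8S,10R)-6-{[tert-butyl(dimethyl)silyl]oxy}-3,10-epoxy-1-hydroxygermacra-2,4,11(13)-trien-12,8-olide (C1 epimers) | C=C1C(=O)O[C@H]2C[C@@]3(C)OC(=CC3O)/C(C)=C\[C@@H](O[Si](C)(C)C(C)(C)C)[C@H]12
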